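## Structural features

The target is a 2,3,5-trisubstituted oxane (O1, C2–C6) with three 4-hydroxyphenyl rings: one on C2, one at the end of an (E)-cinnamyl chain (C1'–C3') on C3, and one on the exocyclic secondary carbinol C7 attached to C5. It has four stereocentres, C2 (R), C3 (S) and C5 (R) in the ring and C7 (R) outside it; C2/C3 and C5/C7 are contiguous pairs separated by the C4 methylene. The three ring substituents are mutually cis, so in the chair with the C3 and C5 arms equatorial the C2 aryl group is axial. The C2 epimer would be all-equatorial, so the target is the less stable benzylic epimer and has to be made and kept under kinetic control. Both oxygenated benzylic carbons (the C2–O1 ether and C7–OH) carry para-oxygenated arenes and ionise easily (benzylic cation in acid, quinone methide from the phenoxide on warming), which would epimerise C2 or C7; the electron-rich styrene and the free phenols are sensitive to oxidants. The real difficulty is the cis-2,3,5 array with an axial aryl group, the configuration of C7 next to a ring centre that offers little facial bias, and telling apart two similar carbon arms on C3 and C5. The key step uses the fact that C1'–C2' on C3 and C7 on C5 sit on cis-1,3 positions: joining C2' to C7 as a C=C bond turns both arms into a cyclohexene (C3, C1', C2', C7, C5, C4) bridged across the oxane. In that 3-oxabicyclo[3.3.1]non-6-ene the cis-1,3 relation is compulsory and the C2 aryl group is equatorial.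

## Logic of the disconnections

22 from 21: the aryl O–acyl bond and the two aryl O–Si bonds are cut last. The free para-hydroxybenzylic C2–O1 and C7–OH bonds are the most ionisable in the molecule, so all earlier chemistry runs on masked phenols. The demand is one mild, cold, basic step with a neutral work-up.

21 from 20: the C7–H bond is cut (carbinol back to ketone). C5 gives little facial bias, so C7 is handed to a chiral reagent. This removes one stereocentre; it demands high facial selectivity on an aryl sec-alkyl ketone without touching the styrene, the ester or C5.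

20 from 19, and 19 from 18 and 5: the C7–aryl bond is cut as a carbonyl addition followed by oxidation. The third arene becomes a reagent already used earlier. The addition must be faster than enolisation at C5 and than attack on the aryl ester; the C7 configuration of 19 does not matter.

18 from 17 and 15: the C2'=C3' bond is cut. This removes the second arene and the E-alkene. The forward step must react at the unbranched formyl group only, give E geometry and not epimerise C5.

15 from 14, and 14 from 13: two S–O bonds and the benzylic C–S bond are cut. Both are routine; the only demand is that the aryl silyl ether survives.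

17 from 12: the two formyl carbons C2' and C7 are rejoined as a C=C bond. Two cis arms become one ring, the C3/C5 relation is locked and the C2 aryl group becomes equatorial. The forward step needs a clean cleavage of the only C=C bond, with the alkene in exactly the 6,7 position.

12 from 9 and 10: O1–C6 and C5–C6 are cut, removing a one-carbon unit. The oxane ring and the C5 stereocentre disappear, leaving a monocyclic carbinol with two stereocentres. The forward step demands closure of the six- and not the seven-membered ring, proton loss away from the bridgehead and retention at the benzylic carbon.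

9 from 7: the aryl O–acyl bond is exchanged for an O–Si bond. The aryl nucleophile needs the silyl ether, the cyclisation needs an electron-poor arene. The cost is one flask; the demand is phenol-selective acylation.

7 from 6: the C2–H bond is cut (carbinol to ketone), again leaving the configuration to a reagent. The demand is that the ring alkene and the α-stereocentre stay untouched.

6 from 3 and 5, and 3 from 1: the C2–aryl bond is cut at the acyl oxidation level. This leads back to a chiral-pool acid whose single stereocentre becomes C3. The demand is mono-addition and no epimerisation α to the carbonyl.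

5 from 4: the aryl C–Mg bond is cut back to the C–Br bond. One batch of the organometallic serves both aryl additions (to 3 and to 18). The demand is a clean magnesium insertion that leaves the aryl silyl ether intact and gives a solution that can be titrated and stored.

## Other disconnections considered

Alternative 1: The cut is at C2–C3 and C5–C7, the two bonds that join an aryl carbinol to a ring carbon. It exposes a hidden twofold symmetry: both pairs are anti and have the same sense once C1' and C6 are treated as equivalent carboxyl carbons. In the forward step the bis-imide A2 is enolised at both ends under MgCl2-catalysed soft-enolisation conditions (Et3N, Me3SiCl), and each enolate adds to the aldehyde A3 to give the anti,anti adduct A1.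
- In favour: four stereocentres (C2, C3, C5, C7) are set in one operation from achiral parts. After reduction, symmetry makes activation of either primary hydroxyl the same event, and only the remote benzylic hydroxyl can close a six-membered ring (O1–C6). The axial aryl group therefore arises without any epimerisable intermediate.
- Against: a double anti-aldol on a 1,5-diacyl unit has to outrun retro-aldol of the mono-adduct and intramolecular acyl transfer. The electron-rich aldehyde A3 is a poor electrophile. Two ionisable para-silyloxybenzylic carbinols must survive auxiliary removal, sulfonylation and cyclisation. The C3 arm ends as CH2OH and still needs an sp3–sp2 coupling to an E-styryl unit at a β-branched primary centre.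
- Comparison: on structure it equals the chosen plan in reaching the all-cis array under kinetic control. It is better in two respects: C7 is set together with the ring centres, and no dialdehyde has to be differentiated. On mechanism the chosen plan enforces the C3/C5 relation geometrically, whereas A1 relies on two independent auxiliary-controlled events. On step economy the two are about equal (roughly ten operations against eleven linear).

Alternative 2: The cut is at O1–C2 and C3–C4. In the forward step the 1-oxadiene A5 and the Z-styrene A6 combine in an inverse-demand [4+2] cycloaddition to the dihydropyran A4.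
- In favour: the route is convergent; the ring and C2/C3 form in one step; suprafacial addition carries the Z geometry into the 2,3-cis relation; the polarity is matched. The two arms are differentiated from the start (ester for C7, silyl ether for C2'), which is better than the chosen plan.
- Against: A5 self-condenses and must be made in situ. A para-oxygenated styrene is likely to react through a polarised, possibly stepwise benzylic pathway, which erodes cis-specificity towards the more stable trans adduct. Absolute control needs a chiral Lewis acid without close analogy for 1,2-disubstituted styrenes. C5 must then come from hydrogenation of a push–pull enol ether next to a benzylic C–O bond that can hydrogenolyse.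
- Comparison: C7 still has to be built from the ester by addition and reduction, so it is equal to the chosen plan there. Step economy is about equal. On mechanism its stereospecificity is not guaranteed, while the bicycle enforces cis.

Alternative 3: The cut is O1–C2 in the sense of an SN2 displacement. In the forward step a Lewis acid activates the geminal diester of cyclopropane A8 and the C6 hydroxyl attacks the benzylic carbon anti to the breaking C–C bond (6-exo-tet). The cis-cyclopropane gives the all-cis oxane A7 with inversion.
- In favour: the opening is stereospecific and gives the axial aryl group directly. C7 is in place before the ring closes, which is better than the chosen plan. The malonyl residue is a differentiated handle for C1'/C2'.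
- Against: the aryl sulfonate that suppresses SN1 scrambling also makes the arene a poor donor, so opening needs forcing activation, under which ionisation returns. A8 already holds four stereocentres and a cis-cyclopropane, so the difficulty moves into the precursor. Removing the aryl sulfonate at the end needs conditions harsher than the target tolerates.
- Comparison: on mechanism it is equal to the chosen plan as a kinetically controlled closure. On structure it is equal or better for C7. On step economy it is clearly longer.

Key step: step 6

Remark on the structures: an atom-by-atom check of the descriptors shows the cyclohexenyl carbinol, the bicyclic ether and the target to be mutually consistent ((S) ring carbon = C3, (R) carbinol = C2, aryl equatorial on the bicycle).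

Remark on the protecting group: the phenol of the C2 arene is carried through the cyclisation and beyond as a pivalate and not as a silyl ether, because a para-silyloxybenzylic alcohol would ionise and the arene would be hydroxymethylated under the acid.

Remark on materials: {4-[(tert-butyldimethylsilyl)oxy]phenyl}methanol 13 is taken to be a catalogue compound. The arylmagnesium bromide 5 is made once as a titrated THF solution, kept under argon and re-titrated before its second use.

## Route

Step 1
Reactants: 1 (S)-cyclohex-3-ene-1-carboxylic acid
Product: 3 (S)-N-methoxy-N-methylcyclohex-3-ene-1-carboxamide, via acyl imidazolide 2 (not isolated)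
Conditions: CDI, CH2Cl2, 0 °C → rt; then MeNHOMe·HCl, rt
Reagents that add atoms: N,O-dimethylhydroxylamine hydrochloride, CNOC.Cl
Why: Amide coupling through the acyl imidazolide; the near-neutral conditions leave the ring stereocentre, the future C3, untouched.

Step 2
Reactants: 4 (4-bromophenoxy)(tert-butyl)dimethylsilane
Product: 5 {4-[(tert-butyldimethylsilyl)oxy]phenyl}magnesium bromide (titrated THF solution)
Conditions: Mg turnings, I2 (cat.), THF, 45 °C → rt; titration, storage under Ar
Reagents that add atoms: magnesium, [Mg]
Why: Grignard reagent formation by insertion of magnesium into the aryl C–Br bond; the aryl silyl ether is inert to the reagent, and the solution serves both aryl additions of the route (steps 3 and 11).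

Step 3
Reactants: 3 (S)-N-methoxy-N-methylcyclohex-3-ene-1-carboxamide; 5 {4-[(tert-butyldimethylsilyl)oxy]phenyl}magnesium bromide
Product: 6 {4-[(tert-butyldimethylsilyl)oxy]phenyl}[(1S)-cyclohex-3-en-1-yl]methanone
Conditions: 5 (1.3 equiv), THF, 0 °C; aq NH4Cl
Reagents that add atoms: none
Why: Weinreb ketone synthesis; the magnesium-chelated tetrahedral adduct survives until the quench, so only one aryl group adds and the α-stereocentre never meets base as a ketone.

Step 4
Reactants: 6 {4-[(tert-butyldimethylsilyl)oxy]phenyl}[(1S)-cyclohex-3-en-1-yl]methanone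
Product: 7 (R)-{4-[(tert-butyldimethylsilyl)oxy]phenyl}[(1S)-cyclohex-3-en-1-yl]methanol
Conditions: (S)-2-methyl-CBS-oxazaborolidine (20 mol %), catecholborane, toluene, –78 → –40 °C; MeOH, then aqueous work-up
Reagents that add atoms: none
Why: Corey–Bakshi–Shibata reduction; with the aryl group as the large substituent the (S)-catalyst should give the (R)-carbinol (future C2), and catecholborane is chosen because it does not hydroborate the ring alkene at low temperature. Any minor carbinol epimer is a diastereomer and can be removed by chromatography.

Step 5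
Reactants: 7 (R)-{4-[(tert-butyldimethylsilyl)oxy]phenyl}[(1S)-cyclohex-3-en-1-yl]methanol
Product: 9 4-[(R)-[(1S)-cyclohex-3-en-1-yl](hydroxy)methyl]phenyl 2,2-dimethylpropanoate, via tetrabutylammonium phenolate 8 (not isolated)
Conditions: Bu4NF, THF, 0 °C; then t-BuCOCl, 0 °C
Reagents that add atoms: pivaloyl chloride, CC(C)(C)C(Cl)=O
Why: Fluoride desilylation and O-acylation of the phenolate in one flask (protecting-group exchange); the phenolate is far more nucleophilic than the secondary hydroxyl towards the hindered acid chloride. The acyloxy group makes the arene electron-poor enough that the benzylic C–O bond should not ionise and the ring should not be hydroxymethylated in step 6.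

Step 6
Reactants: 9 4-[(R)-[(1S)-cyclohex-3-en-1-yl](hydroxy)methyl]phenyl 2,2-dimethylpropanoate; 10 paraformaldehyde (source of formaldehyde)
Product: 12 4-[(1S,2R,5S)-3-oxabicyclo[3.3.1]non-6-en-2-yl]phenyl 2,2-dimethylpropanoate, via hemiformal 11 (not isolated)
Conditions: (CH2O)n, In(OTf)3 (10 mol %), 4 Å MS, CH2Cl2, 0 °C → rt
Reagents that add atoms: none
Why: This is a Prins-type (3,5)-oxonium-ene bicyclisation, the known reaction of (cyclohex-3-enyl)methanols with aldehydes; the carbinol oxygen adds to formaldehyde to give hemiformal 11, which In(OTf)3 ionises to the O1=C6H2 oxocarbenium ion. With the side chain pseudo-axial on the cyclohexene, the nearer alkene carbon (future C5) attacks C6 through a chair-like six-membered transition state; the closure is 6-endo-trig at the oxocarbenium carbon and exo with respect to the alkene, and attack by the farther alkene carbon would need a seven-membered ring. The secondary cation left on the carbocycle loses the adjacent methylene proton, because loss of the bridgehead proton would give an anti-Bredt alkene and triflate does not capture the cation; the C=C bond therefore lies between the future C7 and C2'. The new stereocentre C5 is fixed by the tether, since a three-atom bridge from C3 can only reach the same face, so C3 and C5 are cis. C2 is not made but must be kept: the (R)-carbinol places the aryl group equatorial in the chair transition state, the acyloxy group slows benzylic ionisation and ring hydroxymethylation, and a 2-oxonia-Cope shuffle is impossible because the alkene is bishomoallylic to oxygen. The step needs six- over seven-membered closure, proton loss over capture or hydride shift, and retention at C2; the substrate geometry, the non-nucleophilic counter-ion with catalytic acid, and the ester on the arene secure these in that order.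

Step 7
Reactants: 13 {4-[(tert-butyldimethylsilyl)oxy]phenyl}methanol
Product: 14 5-({4-[(tert-butyldimethylsilyl)oxy]benzyl}sulfanyl)-1-phenyl-1H-tetrazole
Conditions: 1-phenyl-1H-tetrazole-5-thiol, PPh3, DIAD, THF, 0 °C → rt
Reagents that add atoms: 1-phenyl-1H-tetrazole-5-thiol, Sc1nnnn1-c1ccccc1
Why: Mitsunobu thioetherification of a primary benzylic alcohol with the acidic heteroaryl thiol.

Step 8
Reactants: 14 5-({4-[(tert-butyldimethylsilyl)oxy]benzyl}sulfanyl)-1-phenyl-1H-tetrazole
Product: 15 5-({4-[(tert-butyldimethylsilyl)oxy]benzyl}sulfonyl)-1-phenyl-1H-tetrazole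
Conditions: 30% H2O2, (NH4)6Mo7O24·4H2O (10 mol %), EtOH, 0 °C → rt
Reagents that add atoms: hydrogen peroxide, OO
Why: Molybdate-catalysed peroxide oxidation of the sulfide to the sulfone; the aryl silyl ether should tolerate the mildly acidic medium.

Step 9
Reactants: 12 4-[(1S,2R,5S)-3-oxabicyclo[3.3.1]non-6-en-2-yl]phenyl 2,2-dimethylpropanoate
Product: 17 4-[(2R,3R,5R)-5-formyl-3-(2-oxoethyl)oxan-2-yl]phenyl 2,2-dimethylpropanoate, via secondary ozonide 16 (not isolated)
Conditions: O3, CH2Cl2, –78 °C (Sudan Red 7B end point); then PPh3, –78 °C → rt
Reagents that add atoms: ozone, [O-][O+]=O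
Why: Ozonolysis with reductive work-up cleaves the only C=C bond, so C7 and C2' appear as formyl groups on the cis C5 and C3 positions and no stereocentre is touched (the C3 descriptor changes only by priority). The acylated arene is too electron-poor to compete for ozone, and the dialdehyde is used at once.

Step 10
Reactants: 17 4-[(2R,3R,5R)-5-formyl-3-(2-oxoethyl)oxan-2-yl]phenyl 2,2-dimethylpropanoate; 15 5-({4-[(tert-butyldimethylsilyl)oxy]benzyl}sulfonyl)-1-phenyl-1H-tetrazole
Product: 18 4-[(2R,3S,5R)-3-[(2E)-3-{4-[(tert-butyldimethylsilyl)oxy]phenyl}prop-2-en-1-yl]-5-formyloxan-2-yl]phenyl 2,2-dimethylpropanoate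
Conditions: 15, KN(SiMe3)2, DME, –60 °C; then added slowly to 17, DME, –60 °C → rt; aq NH4Cl
Reagents that add atoms: none
Why: Julia–Kocienski olefination; the sulfonyl-stabilised benzylic anion should add to the unbranched formyl group faster than to the α-branched ring formyl group, and Smiles rearrangement with loss of SO2 and the tetrazolone gives the conjugated styrene, expected mainly E. The weakly basic anion, low temperature and inverse addition protect the dialdehyde against aldol closure, and the C5 formyl group is already equatorial, so there is no thermodynamic drive for epimerisation.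

Step 11
Reactants: 18 4-[(2R,3S,5R)-3-[(2E)-3-{4-[(tert-butyldimethylsilyl)oxy]phenyl}prop-2-en-1-yl]-5-formyloxan-2-yl]phenyl 2,2-dimethylpropanoate; 5 {4-[(tert-butyldimethylsilyl)oxy]phenyl}magnesium bromide (solution from step 2)
Product: 19 4-[(2R,3S,5R)-3-[(2E)-3-{4-[(tert-butyldimethylsilyl)oxy]phenyl}prop-2-en-1-yl]-5-[(RS)-{4-[(tert-butyldimethylsilyl)oxy]phenyl}(hydroxy)methyl]oxan-2-yl]phenyl 2,2-dimethylpropanoate (both C7 epimers)
Conditions: 5 (1.5 equiv), THF, –78 °C; aq NH4Cl
Reagents that add atoms: none
Why: Grignard addition to the aldehyde, which at –78 °C should be faster than both enolisation at C5 and attack on the hindered aryl pivalate. Both C7 epimers are expected and both are used, because C7 is reset in steps 12 and 13.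

Step 12
Reactants: 19 4-[(2R,3S,5R)-3-[(2E)-3-{4-[(tert-butyldimethylsilyl)oxy]phenyl}prop-2-en-1-yl]-5-[(RS)-{4-[(tert-butyldimethylsilyl)oxy]phenyl}(hydroxy)methyl]oxan-2-yl]phenyl 2,2-dimethylpropanoate
Product: 20 4-[(2R,3S,5R)-5-{4-[(tert-butyldimethylsilyl)oxy]benzoyl}-3-[(2E)-3-{4-[(tert-butyldimethylsilyl)oxy]phenyl}prop-2-en-1-yl]oxan-2-yl]phenyl 2,2-dimethylpropanoate
Conditions: Dess–Martin periodinane, CH2Cl2, 0 °C → rt
Reagents that add atoms: none
Why: Dess–Martin oxidation of a secondary benzylic alcohol under non-basic conditions, so that C5, now α to a ketone and β to the ring oxygen, should neither epimerise nor eliminate; the styrene is inert.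

Step 13
Reactants: 20 4-[(2R,3S,5R)-5-{4-[(tert-butyldimethylsilyl)oxy]benzoyl}-3-[(2E)-3-{4-[(tert-butyldimethylsilyl)oxy]phenyl}prop-2-en-1-yl]oxan-2-yl]phenyl 2,2-dimethylpropanoate
Product: 21 4-[(2R,3S,5R)-3-[(2E)-3-{4-[(tert-butyldimethylsilyl)oxy]phenyl}prop-2-en-1-yl]-5-[(R)-{4-[(tert-butyldimethylsilyl)oxy]phenyl}(hydroxy)methyl]oxan-2-yl]phenyl 2,2-dimethylpropanoate
Conditions: 2-methyl-CBS-oxazaborolidine (30 mol %, antipode chosen to give 21), catecholborane, toluene, –78 → –30 °C; MeOH, then aqueous work-up
Reagents that add atoms: none
Why: Corey–Bakshi–Shibata reduction under reagent control; the aryl group is the large substituent and the choice of catalyst enantiomer should set (R) at C7. Catecholborane spares the styrene and the aryl ester.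

Step 14
Reactants: 21 4-[(2R,3S,5R)-3-[(2E)-3-{4-[(tert-butyldimethylsilyl)oxy]phenyl}prop-2-en-1-yl]-5-[(R)-{4-[(tert-butyldimethylsilyl)oxy]phenyl}(hydroxy)methyl]oxan-2-yl]phenyl 2,2-dimethylpropanoate
Product: 22 4-[(2R,3S,5R)-5-[(R)-hydroxy(4-hydroxyphenyl)methyl]-3-[(2E)-3-(4-hydroxyphenyl)prop-2-en-1-yl]oxan-2-yl]phenol
Conditions: K2CO3, MeOH (degassed), 0 °C → rt; pH 7 phosphate buffer
Reagents that add atoms: none
Why: Base-catalysed methanolysis removes the aryl ester and both aryl silyl ethers (phenoxide leaving groups) in one operation. Keeping it cold and short, with a neutral work-up and no acid, is meant to avoid quinone-methide or cation formation at C2 and C7.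

## Compound list

1 | (S)-cyclohex-3-ene-1-carboxylic acid | C1[C@H](C(O)=O)CC=CC1 | starting material
2 | [(1S)-cyclohex-3-en-1-yl](1H-imidazol-1-yl)methanone | C1[C@H](C(=O)n2ccnc2)CC=CC1 | intermediate (not isolated)
3 | (S)-N-methoxy-N-methylcyclohex-3-ene-1-carboxamide | C1[C@H](C(=O)N(C)OC)CC=CC1 | intermediate
4 | (4-bromophenoxy)(tert-butyl)dimethylsilane | CC(C)(C)[Si](C)(C)Oc1ccc(Br)cc1 | starting material
5 | {4-[(tert-butyldimethylsilyl)oxy]phenyl}magnesium bromide | CC(C)(C)[Si](C)(C)Oc1ccc([Mg]Br)cc1 | intermediate (titrated THF solution)
6 | {4-[(tert-butyldimethylsilyl)oxy]phenyl}[(1S)-cyclohex-3-en-1-yl]methanone | C1[C@H](C(=O)c2ccc(O[Si](C)(C)C(C)(C)C)cc2)CC=CC1 | intermediate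
7 | (R)-{4-[(tert-butyldimethylsilyl)oxy]phenyl}[(1S)-cyclohex-3-en-1-yl]methanol | C1[C@H]([C@@H](O)c2ccc(O[Si](C)(C)C(C)(C)C)cc2)CC=CC1 | intermediate
8 | tetrabutylammonium 4-[(R)-[(1S)-cyclohex-3-en-1-yl](hydroxy)methyl]phenolate | C1[C@H]([C@@H](O)c2ccc([O-])cc2)CC=CC1.CCCC[N+](CCCC)(CCCC)CCCC | intermediate (not isolated)
9 | 4-[(R)-[(1S)-cyclohex-3-en-1-yl](hydroxy)methyl]phenyl 2,2-dimethylpropanoate | C1[C@H]([C@@H](O)c2ccc(OC(=O)C(C)(C)C)cc2)CC=CC1 | intermediate (key-step precursor)
10 | paraformaldehyde (reacting as formaldehyde) | C=O | starting material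
11 | 4-[(R)-[(1S)-cyclohex-3-en-1-yl](hydroxymethoxy)methyl]phenyl 2,2-dimethylpropanoate | C1[C@H]([C@@H](OCO)c2ccc(OC(=O)C(C)(C)C)cc2)CC=CC1 | intermediate (not isolated)
12 | 4-[(1S,2R,5S)-3-oxabicyclo[3.3.1]non-6-en-2-yl]phenyl 2,2-dimethylpropanoate | C1[C@H]2C[C@@H](C=C1)CO[C@H]2c1ccc(OC(=O)C(C)(C)C)cc1 | intermediate (key-step product)
13 | {4-[(tert-butyldimethylsilyl)oxy]phenyl}methanol | CC(C)(C)[Si](C)(C)Oc1ccc(CO)cc1 | starting material
14 | 5-({4-[(tert-butyldimethylsilyl)oxy]benzyl}sulfanyl)-1-phenyl-1H-tetrazole | CC(C)(C)[Si](C)(C)Oc1ccc(CSc2nnnn2-c2ccccc2)cc1 | intermediate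
15 | 5-({4-[(tert-butyldimethylsilyl)oxy]benzyl}sulfonyl)-1-phenyl-1H-tetrazole | CC(C)(C)[Si](C)(C)Oc1ccc(CS(=O)(=O)c2nnnn2-c2ccccc2)cc1 | intermediate
16 | secondary ozonide (1,2,4-trioxolane) of 12 fused across C6–C7 of the bicycle | C1[C@H]2C[C@@H](C3OOC1O3)CO[C@H]2c1ccc(OC(=O)C(C)(C)C)cc1 | intermediate (not isolated)
17 | 4-[(2R,3R,5R)-5-formyl-3-(2-oxoethyl)oxan-2-yl]phenyl 2,2-dimethylpropanoate | O=CC[C@H]2C[C@@H](C=O)CO[C@H]2c2ccc(OC(=O)C(C)(C)C)cc2 | intermediate
18 | 4-[(2R,3S,5R)-3-[(2E)-3-{4-[(tert-butyldimethylsilyl)oxy]phenyl}prop-2-en-1-yl]-5-formyloxan-2-yl]phenyl 2,2-dimethylpropanoate | CC(C)(C)[Si](C)(C)Oc1ccc(/C=C/C[C@H]2C[C@@H](C=O)CO[C@H]2c2ccc(OC(=O)C(C)(C)C)cc2)cc1 | intermediate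
19 | 4-[(2R,3S,5R)-3-[(2E)-3-{4-[(tert-butyldimethylsilyl)oxy]phenyl}prop-2-en-1-yl]-5-[(RS)-{4-[(tert-butyldimethylsilyl)oxy]phenyl}(hydroxy)methyl]oxan-2-yl]phenyl 2,2-dimethylpropanoate (both C7 epimers) | CC(C)(C)[Si](C)(C)Oc1ccc(/C=C/C[C@H]2C[C@@H](C(O)c3ccc(O[Si](C)(C)C(C)(C)C)cc3)CO[C@H]2c2ccc(OC(=O)C(C)(C)C)cc2)cc1 | intermediate
20 | 4-[(2R,3S,5R)-5-{4-[(tert-butyldimethylsilyl)oxy]benzoyl}-3-[(2E)-3-{4-[(tert-butyldimethylsilyl)oxy]phenyl}prop-2-en-1-yl]oxan-2-yl]phenyl 2,2-dimethylpropanoate | CC(C)(C)[Si](C)(C)Oc1ccc(/C=C/C[C@H]2C[C@@H](C(=O)c3ccc(O[Si](C)(C)C(C)(C)C)cc3)CO[C@H]2c2ccc(OC(=O)C(C)(C)C)cc2)cc1 | intermediate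
21 | 4-[(2R,3S,5R)-3-[(2E)-3-{4-[(tert-butyldimethylsilyl)oxy]phenyl}prop-2-en-1-yl]-5-[(R)-{4-[(tert-butyldimethylsilyl)oxy]phenyl}(hydroxy)methyl]oxan-2-yl]phenyl 2,2-dimethylpropanoate | CC(C)(C)[Si](C)(C)Oc1ccc(/C=C/C[C@H]2C[C@@H]([C@@H](O)c3ccc(O[Si](C)(C)C(C)(C)C)cc3)CO[C@H]2c2ccc(OC(=O)C(C)(C)C)cc2)cc1 | intermediate
22 | 4-[(2R,3S,5R)-5-[(R)-hydroxy(4-hydroxyphenyl)methyl]-3-[(2E)-3-(4-hydroxyphenyl)prop-2-en-1-yl]oxan-2-yl]phenol | Oc1ccc(/C=C/C[C@H]2C[C@@H]([C@@H](O)c3ccc(O)cc3)CO[C@H]2c2ccc(O)cc2)cc1 | target

## Step count and least certain steps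

Total: 14 steps. Longest linear sequence: 11 steps (steps 1, 3–6 and 9–14 from 1). Step 2 (the arylmagnesium solution) and steps 7–8 (the sulfone) are branches.

**Step 6 (key step).** The secondary cation may terminate by another path: hydride shift and proton loss to the isomeric 7-ene, later acid-promoted migration of the C=C bond, or capture. The cleavage in step 9 would then cut at the wrong bond. Residual ionisation at the benzylic carbon is the second concern. The fallback separates C–C bond formation from alkene formation. It sets out from 9 and 10 and comes back at 12. A bromide-terminated Prins cyclisation (Me3SiBr, (CH2O)n, CH2Cl2, –20 → 0 °C) should trap the cation anti to the new C–C bond as the axial bromide 4-[(1S,2R,5R,6S)-6-bromo-3-oxabicyclo[3.3.1]nonan-2-yl]phenyl 2,2-dimethylpropanoate F1. E2 elimination with DBU in toluene at 90 °C can then only take the antiperiplanar hydrogen on the methylene side, since the bridgehead side offers none, and gives 12 with the alkene position fixed by stereoelectronics.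

**Step 10.** Loss of geometric control is the most likely failure, since benzylic sulfonyl anions add reversibly and can give E/Z mixtures with unbranched aldehydes. Some olefination at the ring formyl group, or base-induced enolisation at C5 leading to epimerisation or β-elimination of the ring oxygen, may also occur. The fallback replaces kinetic olefination by a thermodynamically E-selective metathesis. It sets out from 17 and comes back at 18. One equivalent of methylenetriphenylphosphorane (from methyltriphenylphosphonium bromide and KN(SiMe3)2, THF, –78 °C) converts the unbranched formyl group into a vinyl group, giving 4-[(2R,3S,5R)-5-formyl-3-(prop-2-en-1-yl)oxan-2-yl]phenyl 2,2-dimethylpropanoate F2. Cross-metathesis with catalogue tert-butyldimethyl(4-vinylphenoxy)silane, using the second-generation Hoveyda–Grubbs catalyst RuCl2(H2IMes)(=CH-C6H4-2-OiPr) in CH2Cl2 at 40 °C, then gives 18. Site selectivity still rests on the steric difference between the two formyl groups.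

**Step 13.** Facial selectivity may be insufficient: the aryl group and the branched oxanyl group are closer in effective size than aryl and methyl, and the resident C5 centre may oppose the catalyst. The fallback replaces selectivity by separation and recycling. It sets out from 20 and comes back at 21. The carbinol mixture is separated on silica, and the unwanted epimer 4-[(2R,3S,5R)-3-[(2E)-3-{4-[(tert-butyldimethylsilyl)oxy]phenyl}prop-2-en-1-yl]-5-[(S)-{4-[(tert-butyldimethylsilyl)oxy]phenyl}(hydroxy)methyl]oxan-2-yl]phenyl 2,2-dimethylpropanoate F3 is returned to 20 with Dess–Martin periodinane and reduced again. Mitsunobu inversion is not proposed because this benzylic alcohol would ionise.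

**Step 14.** The freed phenoxide on the C2 arene may expel O1 as a para-quinone methide and reclose to the more stable equatorial-aryl epimer. Slow methanolysis of the hindered ester would prolong that exposure. The fallback avoids generating phenoxides in a protic base. It sets out from 21 and comes back at 22. The aryl ester is cleaved reductively with iBu2AlH (CH2Cl2, –78 °C) to 4-[(2R,3S,5R)-3-[(2E)-3-{4-[(tert-butyldimethylsilyl)oxy]phenyl}prop-2-en-1-yl]-5-[(R)-{4-[(tert-butyldimethylsilyl)oxy]phenyl}(hydroxy)methyl]oxan-2-yl]phenol F4. The two silyl ethers are then removed with Bu4NF buffered by acetic acid (THF, 0 °C) to give 22.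

## Further compounds

F1 | step 6 | 4-[(1S,2R,5R,6S)-6-bromo-3-oxabicyclo[3.3.1]nonan-2-yl]phenyl 2,2-dimethylpropanoate | C1[C@H]2C[C@@H]([C@@H](Br)C1)CO[C@H]2c1ccc(OC(=O)C(C)(C)C)cc1
F2 | step 10 | 4-[(2R,3S,5R)-5-formyl-3-(prop-2-en-1-yl)oxan-2-yl]phenyl 2,2-dimethylpropanoate | C=CC[C@H]2C[C@@H](C=O)CO[C@H]2c2ccc(OC(=O)C(C)(C)C)cc2
F3 | step 13 | 4-[(2R,3S,5R)-3-[(2E)-3-{4-[(tert-butyldimethylsilyl)oxy]phenyl}prop-2-en-1-yl]-5-[(S)-{4-[(tert-butyldimethylsilyl)oxy]phenyl}(hydroxy)methyl]oxan-2-yl]phenyl 2,2-dimethylpropanoate | CC(C)(C)[Si](C)(C)Oc1ccc(/C=C/C[C@H]2C[C@@H]([C@H](O)c3ccc(O[Si](C)(C)C(C)(C)C)cc3)CO[C@H]2c2ccc(OC(=O)C(C)(C)C)cc2)cc1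
F4 | step 14 | 4-[(2R,3S,5R)-3-[(2E)-3-{4-[(tert-butyldimethylsilyl)oxy]phenyl}prop-2-en-1-yl]-5-[(R)-{4-[(tert-butyldimethylsilyl)oxy]phenyl}(hydroxy)methyl]oxan-2-yl]phenol | CC(C)(C)[Si](C)(C)Oc1ccc(/C=C/C[C@H]2C[C@@H]([C@@H](O)c3ccc(O[Si](C)(C)C(C)(C)C)cc3)CO[C@H]2c2ccc(O)cc2)cc1
A1 | alternative 1 | (4R,4'R)-3,3'-{(2S,4S)-2,4-bis[(R)-{4-[(tert-butyldimethylsilyl)oxy]phenyl}(hydroxy)methyl]pentanedioyl}bis(4-benzyl-1,3-oxazolidin-2-one) | O=C(N1[C@H](Cc2ccccc2)COC1=O)[C@H]([C@@H](O)c1ccc(O[Si](C)(C)C(C)(C)C)cc1)C[C@@H]([C@@H](O)c1ccc(O[Si](C)(C)C(C)(C)C)cc1)C(=O)N1[C@H](Cc2ccccc2)COC1=O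
A2 | alternative 1 | (4R,4'R)-3,3'-pentanedioylbis(4-benzyl-1,3-oxazolidin-2-one) | O=C(CCCC(=O)N1[C@H](Cc2ccccc2)COC1=O)N1[C@H](Cc2ccccc2)COC1=O
A3 | alternative 1 | 4-[(tert-butyldimethylsilyl)oxy]benzaldehyde | O=Cc1ccc(O[Si](C)(C)C(C)(C)C)cc1
A4 | alternative 2 | methyl (2R,3R)-2-{4-[(tert-butyldimethylsilyl)oxy]phenyl}-3-{2-[(tert-butyldimethylsilyl)oxy]ethyl}-3,4-dihydro-2H-pyran-5-carboxylate | CC(C)(C)[Si](C)(C)OCC[C@H]2CC(C(=O)OC)=CO[C@H]2c2ccc(O[Si](C)(C)C(C)(C)C)cc2
A5 | alternative 2 | methyl 2-formylprop-2-enoate | C=C(C=O)C(=O)OC
A6 | alternative 2 | tert-butyl({(3Z)-4-{4-[(tert-butyldimethylsilyl)oxy]phenyl}but-3-en-1-yl}oxy)dimethylsilane | CC(C)(C)[Si](C)(C)OCC/C=C\c1ccc(O[Si](C)(C)C(C)(C)C)cc1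
A7 | alternative 3 | dimethyl 2-[(2R,3R,5R)-5-[(R)-[(tert-butyldimethylsilyl)oxy]{4-[(tert-butyldimethylsilyl)oxy]phenyl}methyl]-2-{4-[(methylsulfonyl)oxy]phenyl}oxan-3-yl]propanedioate | COC(=O)C(C(=O)OC)[C@H]2C[C@@H]([C@@H](O[Si](C)(C)C(C)(C)C)c3ccc(O[Si](C)(C)C(C)(C)C)cc3)CO[C@H]2c2ccc(OS(C)(=O)=O)cc2
A8 | alternative 3 | dimethyl (2S,3S)-3-[(2R,3R)-3-[(tert-butyldimethylsilyl)oxy]-3-{4-[(tert-butyldimethylsilyl)oxy]phenyl}-2-(hydroxymethyl)propyl]-2-{4-[(methylsulfonyl)oxy]phenyl}cyclopropane-1,1-dicarboxylate | COC(=O)C1(C(=O)OC)[C@H](c2ccc(OS(C)(=O)=O)cc2)[C@@H]1C[C@H](CO)[C@@H](O[Si](C)(C)C(C)(C)C)c1ccc(O[Si](C)(C)C(C)(C)C)cc1
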